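**Plan**
- Retrosynthesis: ring C (the pyranone ring, flavanone numbering) is opened at O1–C2 and C4–C4a together. This leads back to an aryl (E)-3-arylacrylate in which the oxygen that becomes O1 carries the C4–C3=C2 chain as an ester and the carbon that becomes C4a carries iodine. The C2=C3 bond is then cut (Horner–Wadsworth–Emmons) into a ring A aryl phosphonoacetate and a ring B chromene aldehyde.
- Enabling feature: O1–C8a–C4a–C4(=O) of ring C is an ortho-acylphenol and C2 is the β-carbon of its enone. An O-to-C acyl shift from O1 to C4a therefore makes the ketone and at once frees the phenoxide O1 that adds to C2.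
- Forward order: ring A from phloroglucinol (iodination, C-prenylation, silylation of the two less hindered hydroxyls, acylation of the hydroxyl between iodine and prenyl); the pyran ring on ring B by Heck alkenylation and cyclodehydration of 5-bromo-2,4-dihydroxybenzaldehyde; union of the halves by olefination; ring C last; then desilylation.
- Regiochemistry: iodine marks C4a, the prenyl group already sits on C8, and the silyl ether on O5 leaves O1 as the only oxygen able to close ring C, so no 6-prenyl isomer can form.
- Stereochemistry: C2 (S), the only stereocentre, is set in the ring-closing oxa-Michael addition under a cinchona-derived bifunctional thiourea and is not touched afterwards.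

Key step: step 8

Assumption: one pseudoenantiomer of the thiourea is taken to deliver O1 to the face of C2 that gives the 2S product; whether it is the quinidine- or the quinine-derived one is fixed in a first screen.

Step 1
Reactants: 1 phloroglucinol (benzene-1,3,5-triol)
Product: 2 2-iodobenzene-1,3,5-triol
Conditions: I2 (1.0 equiv), NaHCO3, THF/H2O, 0 °C → rt
Reagents that add atoms: iodine, II
Why: Electrophilic aromatic iodination of the very electron-rich ring, whose three CH positions are equivalent, so one equivalent of iodine buffered by bicarbonate should give the mono-iodide as a single regioisomer.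

Step 2
Reactants: 2 2-iodobenzene-1,3,5-triol; 3 prenyl bromide (1-bromo-3-methylbut-2-ene)
Product: 4 2-iodo-4-(3-methylbut-2-en-1-yl)benzene-1,3,5-triol
Conditions: 3 (1.0 equiv, slow addition), 1 M aq. KOH (1.0 equiv), 0 °C → rt
Reagents that add atoms: none
Why: C-alkylation of the ambident phloroglucinol monoanion, favoured over O-alkylation in water where the oxygen is hydrogen-bonded; the two free ring carbons of 2 are equivalent, so mono-prenylation leads to one constitution only.

Step 3
Reactants: 4 2-iodo-4-(3-methylbut-2-en-1-yl)benzene-1,3,5-triol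
Product: 5 3,5-bis[(tert-butyldimethylsilyl)oxy]-2-iodo-6-(3-methylbut-2-en-1-yl)phenol
Conditions: TBSCl (2.1 equiv), imidazole, CH2Cl2, 0 °C
Reagents that add atoms: tert-butyldimethylsilyl chloride (TBSCl), CC(C)(C)[Si](C)(C)Cl
Why: Silyl ether formation under steric control: the two hydroxyls that have a ring hydrogen as one neighbour should react first, and the hydroxyl flanked by iodine and the prenyl group, which must later carry the acyl group, should stay free.

Step 4
Reactants: 5 3,5-bis[(tert-butyldimethylsilyl)oxy]-2-iodo-6-(3-methylbut-2-en-1-yl)phenol; 6 diethylphosphonoacetic acid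
Product: 7 3,5-bis[(tert-butyldimethylsilyl)oxy]-2-iodo-6-(3-methylbut-2-en-1-yl)phenyl 2-(diethoxyphosphoryl)acetate
Conditions: DCC, DMAP (cat.), CH2Cl2, 0 °C → rt
Reagents that add atoms: none
Why: Steglich esterification; the carbodiimide-activated phosphonoacetic acid is a small, reactive acyl donor that should acylate even a phenol with two ortho substituents.

Step 5
Reactants: 8 5-bromo-2,4-dihydroxybenzaldehyde; 9 2-methylbut-3-en-2-ol
Product: 11 7-hydroxy-2,2-dimethyl-2H-chromene-6-carbaldehyde, via allylic alcohol 10 (not isolated)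
Conditions: Pd(OAc)2 (5 mol%), P(o-tolyl)3 (10 mol%), Et3N, DMF, 100 °C; then TsOH·H2O (5 mol%), toluene, 60 °C
Reagents that add atoms: none
Why: Heck reaction at the terminal carbon of a tertiary allylic alcohol (which cannot isomerize to a carbonyl compound), then acid-catalysed cyclodehydration through the allyl cation stabilized by the ortho and para hydroxyls; the place of bromine in 8 fixes the linear fusion of the pyran ring (oxygen on C4, vinyl carbon on C5).

Step 6
Reactants: 11 7-hydroxy-2,2-dimethyl-2H-chromene-6-carbaldehyde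
Product: 12 7-[(tert-butyldimethylsilyl)oxy]-2,2-dimethyl-2H-chromene-6-carbaldehyde
Conditions: TBSCl, imidazole, DMF, rt
Reagents that add atoms: tert-butyldimethylsilyl chloride (TBSCl), CC(C)(C)[Si](C)(C)Cl
Why: Standard silyl ether formation; it keeps the oxygen ortho to the side chain from acting as an acid or nucleophile in steps 7 and 8 and is removed with the other two silyl groups at the end.

Step 7
Reactants: 7 3,5-bis[(tert-butyldimethylsilyl)oxy]-2-iodo-6-(3-methylbut-2-en-1-yl)phenyl 2-(diethoxyphosphoryl)acetate; 12 7-[(tert-butyldimethylsilyl)oxy]-2,2-dimethyl-2H-chromene-6-carbaldehyde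
Product: 13 3,5-bis[(tert-butyldimethylsilyl)oxy]-2-iodo-6-(3-methylbut-2-en-1-yl)phenyl (2E)-3-{7-[(tert-butyldimethylsilyl)oxy]-2,2-dimethyl-2H-chromen-6-yl}prop-2-enoate
Conditions: LiCl, i-Pr2NEt, MeCN, rt
Reagents that add atoms: none
Why: Horner–Wadsworth–Emmons olefination of the stabilized aryl phosphonoacetate under mild LiCl/amine conditions, which should give the E-alkene and join ring A and ring B through C2=C3 without touching the aryl ester, the iodide or the silyl ethers.

Step 8
Reactants: 13 3,5-bis[(tert-butyldimethylsilyl)oxy]-2-iodo-6-(3-methylbut-2-en-1-yl)phenyl (2E)-3-{7-[(tert-butyldimethylsilyl)oxy]-2,2-dimethyl-2H-chromen-6-yl}prop-2-enoate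
Product: 17 (2S)-5,7-bis[(tert-butyldimethylsilyl)oxy]-2-{7-[(tert-butyldimethylsilyl)oxy]-2,2-dimethyl-2H-chromen-6-yl}-8-(3-methylbut-2-en-1-yl)-2,3-dihydro-4H-chromen-4-one, via aryllithium 14 (not isolated), via lithium chalcone phenoxide 15 (not isolated), via chalcone 16 (not isolated)
Conditions: n-BuLi (1.05 equiv), THF, −100 → −78 °C; AcOH (1.0 equiv), −78 → −40 °C; THF exchanged for toluene, lithium salts filtered off; 1-[3,5-bis(trifluoromethyl)phenyl]-3-(6′-methoxycinchonan-9-yl)thiourea (10 mol%, 9-epi-quinidine or 9-epi-quinine series, the pseudoenantiomer chosen for the 2S product), toluene, −20 °C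
Reagents that add atoms: none
Why: Proposed new method: iodine–lithium exchange at the C–I bond, which should outrun addition of n-BuLi to the hindered aryl ester at −100 °C, gives aryllithium 14; its carbanion attacks the ester carbonyl on the neighbouring oxygen through a four-membered lithium alkoxide that collapses to phenoxide 15, so the C4–C4a bond is made and O1 is set free in the same event (anionic Fries type O-to-C 1,3-acyl shift). After protonation to chalcone 16, the quinuclidine nitrogen of the catalyst pairs with the only acidic hydroxyl (O1–H) while the thiourea binds the ketone oxygen, and O1 adds to C2 of the enone to form the O1–C2 bond. The closest known reaction types are the halogen–lithium-exchange-induced acyl migration of ortho-haloaryl esters to ortho-hydroxyaryl ketones and the cinchona-base-catalysed oxa-Michael cyclization of 2′-hydroxychalcones and other ortho-enoylphenols to chroman-4-ones; what is new is their merger in one flask on an aryl 3-arylacrylate with catalyst control at C2. Ring C closes in the 6-endo-trig mode, and the new stereocentre C2 is controlled by the catalyst alone (attack on the enone face left open in the ion-paired, hydrogen-bonded complex), since the substrate has no other stereocentre. The site selectivity is secured by the substrate: iodine marks C4a, the prenyl group occupies the other carbon ortho to the ester oxygen, the acyl group travels from the very oxygen that becomes O1, and the silyl ether on O5 keeps that oxygen from closing the ring to the 6-prenyl isomer. The points to watch are 1,2-attack of the aryl anion at the lithium-chelated carbonyl over 1,4-attack at C2 (which would need the disfavoured E rotamer of the ester), and a cold ring closure so that reversible ring opening does not erode the enantiomeric purity.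

Step 9
Reactants: 17 (2S)-5,7-bis[(tert-butyldimethylsilyl)oxy]-2-{7-[(tert-butyldimethylsilyl)oxy]-2,2-dimethyl-2H-chromen-6-yl}-8-(3-methylbut-2-en-1-yl)-2,3-dihydro-4H-chromen-4-one
Product: 18 (2S)-5,7-dihydroxy-2-(7-hydroxy-2,2-dimethyl-2H-chromen-6-yl)-8-(3-methylbut-2-en-1-yl)-2,3-dihydro-4H-chromen-4-one (CNP0150213.1)
Conditions: HF·pyridine, pyridine, THF, 0 °C → rt
Reagents that add atoms: none
Why: Fluoride-mediated cleavage of the three aryl silyl ethers in a pyridine-buffered, weakly acidic medium, which should avoid both the phenoxide-induced ring opening of ring C (retro-oxa-Michael, loss of configuration at C2) and the strong acid that would cyclize the prenyl group onto the 7-hydroxyl.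

**Compound list**
1 | phloroglucinol (benzene-1,3,5-triol) | Oc1cc(O)cc(O)c1 | starting material
2 | 2-iodobenzene-1,3,5-triol | Oc1cc(O)c(I)c(O)c1 | intermediate
3 | prenyl bromide (1-bromo-3-methylbut-2-ene) | CC(C)=CCBr | starting material
4 | 2-iodo-4-(3-methylbut-2-en-1-yl)benzene-1,3,5-triol | CC(C)=CCc1c(O)cc(O)c(I)c1O | intermediate
5 | 3,5-bis[(tert-butyldimethylsilyl)oxy]-2-iodo-6-(3-methylbut-2-en-1-yl)phenol | CC(C)=CCc1c(O[Si](C)(C)C(C)(C)C)cc(O[Si](C)(C)C(C)(C)C)c(I)c1O | intermediate
6 | diethylphosphonoacetic acid [2-(diethoxyphosphoryl)acetic acid] | CCOP(=O)(CC(=O)O)OCC | starting material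
7 | 3,5-bis[(tert-butyldimethylsilyl)oxy]-2-iodo-6-(3-methylbut-2-en-1-yl)phenyl 2-(diethoxyphosphoryl)acetate | CC(C)=CCc1c(O[Si](C)(C)C(C)(C)C)cc(O[Si](C)(C)C(C)(C)C)c(I)c1OC(=O)CP(=O)(OCC)OCC | intermediate
8 | 5-bromo-2,4-dihydroxybenzaldehyde | O=Cc1cc(Br)c(O)cc1O | starting material
9 | 2-methylbut-3-en-2-ol | CC(C)(O)C=C | starting material
10 | (E)-2,4-dihydroxy-5-(3-hydroxy-3-methylbut-1-en-1-yl)benzaldehyde | CC(C)(O)/C=C/c1cc(C=O)c(O)cc1O | intermediate
11 | 7-hydroxy-2,2-dimethyl-2H-chromene-6-carbaldehyde | CC1(C)C=Cc2cc(C=O)c(O)cc2O1 | intermediate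
12 | 7-[(tert-butyldimethylsilyl)oxy]-2,2-dimethyl-2H-chromene-6-carbaldehyde | CC1(C)C=Cc2cc(C=O)c(O[Si](C)(C)C(C)(C)C)cc2O1 | intermediate
13 | 3,5-bis[(tert-butyldimethylsilyl)oxy]-2-iodo-6-(3-methylbut-2-en-1-yl)phenyl (2E)-3-{7-[(tert-butyldimethylsilyl)oxy]-2,2-dimethyl-2H-chromen-6-yl}prop-2-enoate | CC(C)=CCc1c(O[Si](C)(C)C(C)(C)C)cc(O[Si](C)(C)C(C)(C)C)c(I)c1OC(=O)/C=C/c1cc2C=CC(C)(C)Oc2cc1O[Si](C)(C)C(C)(C)C | intermediate
14 | aryllithium from 13 (lithium in place of iodine) | CC(C)=CCc1c(O[Si](C)(C)C(C)(C)C)cc(O[Si](C)(C)C(C)(C)C)c([Li])c1OC(=O)/C=C/c1cc2C=CC(C)(C)Oc2cc1O[Si](C)(C)C(C)(C)C | intermediate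
15 | lithium phenoxide of chalcone 16 | CC(C)=CCc1c(O[Si](C)(C)C(C)(C)C)cc(O[Si](C)(C)C(C)(C)C)c(C(=O)/C=C/c2cc3C=CC(C)(C)Oc3cc2O[Si](C)(C)C(C)(C)C)c1[O-].[Li+] | intermediate
16 | (2E)-1-{4,6-bis[(tert-butyldimethylsilyl)oxy]-2-hydroxy-3-(3-methylbut-2-en-1-yl)phenyl}-3-{7-[(tert-butyldimethylsilyl)oxy]-2,2-dimethyl-2H-chromen-6-yl}prop-2-en-1-one | CC(C)=CCc1c(O[Si](C)(C)C(C)(C)C)cc(O[Si](C)(C)C(C)(C)C)c(C(=O)/C=C/c2cc3C=CC(C)(C)Oc3cc2O[Si](C)(C)C(C)(C)C)c1O | intermediate
17 | (2S)-5,7-bis[(tert-butyldimethylsilyl)oxy]-2-{7-[(tert-butyldimethylsilyl)oxy]-2,2-dimethyl-2H-chromen-6-yl}-8-(3-methylbut-2-en-1-yl)-2,3-dihydro-4H-chromen-4-one | CC(C)=CCc1c(O[Si](C)(C)C(C)(C)C)cc(O[Si](C)(C)C(C)(C)C)c2c1O[C@H](c1cc3C=CC(C)(C)Oc3cc1O[Si](C)(C)C(C)(C)C)CC2=O | intermediate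
18 | (2S)-5,7-dihydroxy-2-(7-hydroxy-2,2-dimethyl-2H-chromen-6-yl)-8-(3-methylbut-2-en-1-yl)-2,3-dihydro-4H-chromen-4-one | CC(C)=CCc1c(O)cc(O)c2c1O[C@H](c1cc3c(cc1O)OC(C)(C)C=C3)CC2=O | target

Total steps: 9. Longest linear sequence: 7 steps (steps 1, 2, 3, 4, 7, 8, 9).

**Steps most likely to fail**

1. Step 8 (Proposed new method). The ring closure of an enone that offers the catalyst only one carbonyl to bind may show insufficient facial discrimination. Reversible ring opening under the basic catalyst may erode the enantiomeric purity. The aryl anion may also be diverted, by 1,4-addition to the enoate or by a 1,3-shift of the neighbouring silyl group from oxygen to carbon. The fallback sets out from 13 and comes back at 17, and takes the stereochemistry from a resolution instead of a catalyst-controlled bond formation. The acyl shift is run as in step 8 (n-BuLi, THF, −100 °C; AcOH), and chalcone 16 is closed without a chiral catalyst (DBU, catalytic, toluene, rt) to the racemic silylated flavanone F1. Kinetic resolution by asymmetric transfer hydrogenation (Cp*RhCl[(R,R)-TsDPEN], HCO2H/Et3N, EtOAc, rt, stopped near half conversion) is expected to reduce the 2R ketone to the (2R,4R)-cis-flavan-4-ol F2 and to leave the 2S ketone 17, which is separated by chromatography.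

2. Step 2. O-alkylation and a second C-alkylation of the ambident anion may compete with mono-C-prenylation, and the iodide may be lost under the basic aqueous conditions. The fallback sets out from 2 and comes back at 5, so it also replaces step 3, and brings the prenyl group in through oxygen. The two less hindered hydroxyls of 2 are silylated (TBSCl, imidazole, DMF) to 3,5-bis[(tert-butyldimethylsilyl)oxy]-2-iodophenol F3. O-Alkylation with 3-chloro-3-methylbut-1-yne (CuCl2 cat., DBU, MeCN, 0 °C) gives the 1,1-dimethylpropargyl ether F4. Semihydrogenation (H2, Pd/CaCO3 poisoned with Pb(OAc)2, quinoline, EtOAc) gives the 1,1-dimethylallyl ether F5. Aromatic Claisen rearrangement (toluene, 110 °C) then carries the allyl unit, with inversion of its ends, to the only free ortho carbon and gives 5.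

3. Step 5. Oxidative addition of palladium into the electron-rich, phenoxide-bearing aryl bromide may be slow and the catalyst may decompose; the chromene may oligomerize under acid during the cyclodehydration. The fallback sets out from 8 and comes back at 11, and forms the pyran ring by oxidation instead of dehydration. Stille coupling of 8 with tributyl(3-methylbut-2-en-1-yl)stannane (Pd(PPh3)4, DMF, 90 °C) gives 2,4-dihydroxy-5-(3-methylbut-2-en-1-yl)benzaldehyde F6. Oxidative cyclization with DDQ (toluene, 80 °C), through the ortho-quinone methide and 6π-electrocyclization onto the 4-hydroxyl, gives 11.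

**Further compounds**
F1 | step 8 | rac-5,7-bis[(tert-butyldimethylsilyl)oxy]-2-{7-[(tert-butyldimethylsilyl)oxy]-2,2-dimethyl-2H-chromen-6-yl}-8-(3-methylbut-2-en-1-yl)-2,3-dihydro-4H-chromen-4-one | CC(C)=CCc1c(O[Si](C)(C)C(C)(C)C)cc(O[Si](C)(C)C(C)(C)C)c2c1OC(c1cc3C=CC(C)(C)Oc3cc1O[Si](C)(C)C(C)(C)C)CC2=O
F2 | step 8 | (2R,4R)-5,7-bis[(tert-butyldimethylsilyl)oxy]-2-{7-[(tert-butyldimethylsilyl)oxy]-2,2-dimethyl-2H-chromen-6-yl}-8-(3-methylbut-2-en-1-yl)-3,4-dihydro-2H-chromen-4-ol | CC(C)=CCc1c(O[Si](C)(C)C(C)(C)C)cc(O[Si](C)(C)C(C)(C)C)c2c1O[C@@H](c1cc3C=CC(C)(C)Oc3cc1O[Si](C)(C)C(C)(C)C)C[C@H]2O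
F3 | step 2 | 3,5-bis[(tert-butyldimethylsilyl)oxy]-2-iodophenol | Oc1cc(O[Si](C)(C)C(C)(C)C)cc(O[Si](C)(C)C(C)(C)C)c1I
F4 | step 2 | 2-iodo-1-(2-methylbut-3-yn-2-yloxy)-3,5-bis[(tert-butyldimethylsilyl)oxy]benzene | C#CC(C)(C)Oc1cc(O[Si](C)(C)C(C)(C)C)cc(O[Si](C)(C)C(C)(C)C)c1I
F5 | step 2 | 2-iodo-1-(2-methylbut-3-en-2-yloxy)-3,5-bis[(tert-butyldimethylsilyl)oxy]benzene | C=CC(C)(C)Oc1cc(O[Si](C)(C)C(C)(C)C)cc(O[Si](C)(C)C(C)(C)C)c1I
F6 | step 5 | 2,4-dihydroxy-5-(3-methylbut-2-en-1-yl)benzaldehyde | CC(C)=CCc1cc(C=O)c(O)cc1O
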